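The runs come from a simulation from invented constants; the scatter is artificial.

The pitfall is to see the substrate percentages of cedar and maple nearly coincide and to call the loss plain first order.

all flasks: gas phase 160 mM (held)

| run | substrate | remark | time |
|---|---|---|---|
| cedar | 0.40 M | run made earlier |  |
| maple | 0.60 M | run made earlier |  |
| south-west | 0.80 M |  | 12 h |
| east | 0.80 M |  | 25 h |
| west | 0.80 M |  | 50 h |

- cedar (time / h: target / %, side product / %, substrate / %): 2.00: 3.9, 0, 94.9; 5.00: 16.6, 0.9, 81.4; 10.0: 36.4, 2.4, 58.2; 15.0: 51.1, 4.5, 41.4
- maple (time / h: target / %, side product / %, substrate / %): 2.00: 3.9, 0.1, 94.5; 5.00: 15.2, 1.4, 82.1; 10.0: 31.3, 3.4, 61.4; 15.0: 44.7, 6.8, 44.0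

(standard deviation of a reading: 0.3 percentage points)

1. which of these there is most of at the end, counted by the substrate in it, south-west (side product / substrate / target)
2. which of these there is most of at the end, counted by the substrate in it, east (side product / substrate / target)
3. which of these there is most of at the end, counted by the substrate in it, west (side product / substrate / target)
4. how much there is at the end of the one of these that leads, in percent of the substrate charged: south-west
5. how much there is at the end of the one of these that leads, in percent of the substrate charged: east
6. how much there is at the end of the one of these that leads, in percent of the substrate charged: west

- a species is counted by the substrate in it: one self-condensation product or side product counts as two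
- at the start none of the gas is dissolved
- steps under discussion: substrate + dissolved gas -> target; dissolved gas -> decomposition product; 2 substrate -> self-condensation product; gas phase <-> dissolved gas; substrate + target -> side product

But the two runs differ. We define a lifetime r, the time in which substrate falls by a factor e once reaction is under way; it is the inverse of a pseudo-first-order constant. Between 5.00 h and 15.0 h, the readings give 14.8 h in cedar and 16.0 h in maple, so maple's lifetime is longer than cedar's.

We read this by treating dissolved gas as steady, with what crosses in being consumed at once. A richer charge then holds the gas lower, and each substrate lasts longer. Cedar's line, run back to full charge, gives a lag L of 1.96 h while the gas first dissolves.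

So r rises with the charge, and we carry the straight line through cedar and maple onward. At 0.80 M this gives the charge lifetime r = 17.3 h.

Our own reckoning, exp(−(t−L)/r), leaves 55.9% of the substrate in south-west, 26.3% in east and 6.20% in west. But r should shorten as substrate falls, and our late figures stand above the forecast's 22% and 2%.

The forecast says substrate at 56% in south-west, target at 56% in east and target at 69% in west, since “gas transfer limits the reaction”.

The flasks give substrate at 56.5% in south-west, target at 56.7% in east and target at 70.9% in west.

    substrate + dissolved gas → target (k = 0.588 /M/h)
    dissolved gas → decomposition product (k = 4.91 × 10⁻⁵ /h)
    2 substrate → self-condensation product (k = 0.00376 /M/h)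
    gas phase ⇌ dissolved gas, rate k4*(csat - [dissolved gas]) (kL = 0.334 /h)
    substrate + target → side product (k = 0.0266 /M/h)

South-west's result implies a lifetime of 17.6 h, beside our 17.3 h. Substrate leads there in part through the drag of the gas crossing, together with the early hour. With that drag taken away, south-west's substrate drops from 56.5% to 28.4% and the forecast's first answer would be wrong. The same flask read at 20 h already has target in the lead.

For a neighbour of south-west charged with 0.32 M, the same line takes r down to 14.3 h, which leaves 49.5% of the substrate. The computed flask holds 49.8% of its substrate.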